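## Structural features

Compound 24 is a p-terphenyl: a central benzene ring is joined through C3 and C6 by two biaryl single bonds to two 4-hydroxyphenyl rings. The central ring is fully substituted, with benzoate esters on the neighbouring carbons C1 and C2 and free hydroxyls on the neighbouring carbons C4 and C5, so the molecule has a mirror plane through the C1–C2 and C4–C5 bonds. There is no stereocentre, so no stereocentres stand next to each other. The only stereochemical elements on the route are transient: a quaternary carbon and an alkene geometry in the key-step precursor. The fragile groups are the two aryl benzoates, which bases and nucleophiles cleave or shift, and the electron-rich catechol and phenols, which oxidise easily to quinones. The real difficulty is not the carbon skeleton but the fixed order of six substituents on one ring and the division of four ring oxygens into an acylated pair and a free pair. The key step exploits the repeating sequence aryl, oxygen, oxygen around the ring. C4, C3, C2 and C1 correspond to the carbonyl carbon, the aryl-bearing carbon, the alkoxy-bearing carbon and the sp3 carbon of a cyclobutenone, and C6 and C5 to an alkenyl arm on that sp3 carbon, so the ring closes by forming the C4–C5 bond alone.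

## Logic of the disconnections

From 24 back to 23: the four phenolic O–H bonds are replaced by O-benzyl ethers. The cut is placed last because the free catechol and phenols are the oxidation-prone part of 24 and the benzoates the base-sensitive part, and hydrogenolysis is neutral and leaves aryl esters alone. The gain is that every earlier intermediate is a fully capped, robust arene. The demand is that 23 contains nothing else reducible and that no nucleophilic solvent is used.

From 23 back to 21 (through 22): the O2–acyl bond is cut and O2 is given an acid-labile 4-methoxybenzyl ether. This tells O2 apart from O4 and O5 while staying inert to organolithiums and heat. The demand is an acidolysis that spares four benzyl ethers and the O1 benzoate, with the liberated benzylic cation intercepted before it alkylates the electron-rich rings.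

From 21 back to 20: the O4–benzyl bond is cut. The ring-forming step unavoidably delivers O4 as a free phenol, and capping it with the group O5 already carries makes O4 and O5 equivalent for the final step. The demand is O-alkylation of a doubly flanked phenol without disturbing the aryl ester.

From 20 back to 17: the ring bond C4–C5 is cut and C1 is reconnected to C4, turning the hexasubstituted arene into a four-membered ring with a two-carbon arm. The ordering of six substituents then reduces to two successive carbonyl additions to a squarate core, and the four oxygens already carry four different groups. The demand is a ring opening in which the oxygen on the sp3 carbon rotates outward, under conditions free of acid and nucleophiles.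

From 17 back to 8 and 14 (through 15 and 16): the C1–C6 bond and the O1–acyl bond are cut. C1 is a carbinol carbon, so it arises by adding an alkenyl nucleophile to a ketone, and acylating the resulting alkoxide installs a benzoate that stays to the end. The forward step must attack the carbonyl of 8 next to the alkoxy-bearing carbon, which is favoured because the other carbonyl is a vinylogous ester. The nucleophile 15 must hold lithium cis to the ether oxygen, since the other isomer has lithium anti to a leaving alkoxide and would fragment. By the sequence rule that reagent is E, while the bromide 14 it comes from and the alkene of 17 it produces are both Z. The descriptor changes because lithium ranks below the aryl carbon whereas bromine and the ring carbon rank above it; the geometry itself is retained throughout.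

From 14 back to 12, and from 12 back to 9 and 10: the C6–Br bond is cut, then the C5=C6 double bond. A bromine on the aryl-bearing carbon of an enol ether is the normal outcome of bromination and dehydrobromination, and the enol ether is one olefination from an aromatic aldehyde. This is two steps, against four or more for a route from the arylacetaldehyde oxidation level. The demand is elimination in the right direction and a usable geometric outcome.

From 8 back to 4 and 5 (through 6 and 7): the C3–aryl bond is cut. Single addition of an aryl nucleophile to a squarate carbonyl, followed by allylic ionisation, moves the double bond, unveils a ketone and leaves exactly one alkoxy group. The demand is mono-addition and a rearrangement that sheds one 4-methoxybenzyl group only.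

From 4 back to 1 and 2 (through 3): the two ring C–O ester bonds are cut, so that two molecules of 2 are joined to one molecule of 1. The diester is not a catalogue compound, and acid-catalysed esterification would destroy 2. The vinylogous acid is therefore activated as its dichloride and both equivalents of the alcohol are introduced under basic conditions.

## Other disconnections considered

Alternative 1: The cut removes three bonds of the central ring at once (C1–C2, C3–C4 and C5–C6). It leads back to a diyne A2, in which two aryl ynol ether units are tied through their oxygens by a di-tert-butylsilylene bridge, and to the diborylated alkyne A3. In the forward key step a [2+2+2] cyclotrimerisation mediated by CpCo(CO)2 would join them to the benzodioxasilole A1, which has the bridged oxygens on one adjacent pair of carbons and two boron atoms on the other. Oxidation of the two C–B bonds, benzoylation of the new catechol, and removal of the silylene and benzyl groups would give 24.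
- In its favour: it uses the mirror symmetry of 24, delivers the two oxygen pairs already distinguished, is convergent, and needs about six to seven steps against nine. On use of symmetry and on step count it is the better plan.
- Against it here: A2 is a bis(silyl ynol ether), a class prone to hydrolysis and to isomerisation to silylketenes. A3 is hindered and electron-poor. A benzene carrying two aryl and two boryl groups on adjacent positions is sterically demanding for a metallacycle pathway, so homo-oligomerisation and stable cyclobutadiene complexes are likely diversions.
- Comparison: structurally both plans fix the substituent order by connectivity, and here the alternative is the equal of the chosen plan. Mechanistically the chosen plan relies on a unimolecular pericyclic cascade with close precedent, whereas A1 requires an unprecedented substrate class in a metal-mediated step, so the chosen plan is the more dependable.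

Alternative 2: The cut is made at C2–C3 and C5–C6, which divides the central ring into two identical three-carbon units, each an arylpyruvate ester A4. In the forward key step an alkoxide-mediated head-to-tail double Claisen condensation would acylate each benzylic carbon with the ester carbon of the partner and close the dihydroxyquinone A5.
- In its favour: the whole carbon and oxygen framework comes from one monomer in one bond-forming operation, which is biomimetic and a known reaction class for terphenylquinones. On step count to the skeleton and on symmetry it is clearly the better plan.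
- Against it here: the two free hydroxyls of A5 are para to each other, whereas 24 needs acyl groups on adjacent oxygens. After reduction the four hydroxyls are nearly equivalent and nothing directs 1,2-dibenzoylation over the 1,4 and 1,5 patterns. Masking one catechol pair would be statistical. Arylpyruvates can also self-condense by aldol addition and lactonisation.
- Comparison: on structure the alternative leaves the central problem of oxygen differentiation unsolved, where the chosen plan solves it by construction. On mechanism it uses two intermolecular condensations under equilibrium control against one intramolecular cascade. The steps saved on the skeleton would probably be spent again on protecting-group work and separations.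

Alternative 3: The cut is made at the C4–O and C5–O bonds and leads back to the terphenyl catechol A6, itself reachable by a double Suzuki coupling. In the forward key step A6 would be oxidised at a carbon anode in benzyl alcohol A8 to the ortho-quinone, which adds A8 at C4, is re-oxidised, adds A8 again at C5 and is oxidised once more to the dialkoxy ortho-quinone A7. Reduction, dibenzoylation of the regenerated catechol and hydrogenolysis would give 24.
- In its favour: A6 is a simple skeleton. The original catechol oxygens become the benzoates and the new ethers become the free hydroxyls, so the pairs are differentiated by construction with use of the symmetry. The oxidant is reagent-free, and about five to six steps are needed. On step count it is the better plan, and on oxygen placement it is the equal of the chosen plan.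
- Against it here: anodic dialkoxylation of catechols is established for methanol, but A8 is itself oxidisable near the required potential, is a poor electrolysis medium and is a bulkier nucleophile. Each position to be attacked is flanked by an aryl group, the benzyloxyphenyl rings are oxidisable, and A7 is a doubly vinylogous ester open to further addition.
- Comparison: mechanistically the alternative needs two intermolecular additions interleaved with three electron-transfer stages to work on a hindered substrate, whereas the chosen plan needs one thermal isomerisation. The chosen plan is longer, but each of its bond formations has close analogy.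

Key step: step 6

Remark on names: in 17 the benzoate oxygen and the alkenyl group share the sp3 ring carbon (C1 of the cyclobutenyl ester), the 4-methoxybenzyloxy group is on C2 and the aryl group on C3 next to the C4 ketone. A name that places the alkenyl group on the oxo-bearing carbon does not describe a possible structure.

Remark on the group at O2: the 4-methoxybenzyl ether is kept in preference to a tert-butyl ether (which di-tert-butyl squarate would deliver) because it cannot be lost by thermal elimination at the temperature of step 6.

Assumption: aldehyde 9 and phosphonium salt 10 are treated as catalogue materials; 10 is otherwise one step from benzyl chloromethyl ether and PPh3.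

## Route

Step 1
Reactants: 1 squaric acid; 2 4-methoxybenzyl alcohol (two equivalents are consumed)
Product: 4 bis(4-methoxybenzyl) squarate (3,4-bis[(4-methoxybenzyl)oxy]cyclobut-3-ene-1,2-dione), via squaryl dichloride 3 (not isolated)
Conditions: (COCl)2 (2.2 equiv), cat. DMF, CH2Cl2, reflux; evaporate; then 2 (2.2 equiv), i-Pr2NEt (2.5 equiv), CH2Cl2, −20 °C → rt
Reagents that add atoms: 4-methoxybenzyl alcohol (the second equivalent of 2), COc1ccc(CO)cc1
Why: Vilsmeier-type activation converts the vinylogous acid into its dichloride, and addition–elimination of one molecule of the alcohol at each of the two vinylogous acid chloride carbons gives the diester. The hindered amine removes HCl so that the acid-labile benzylic groups survive; direct acid-catalysed esterification is avoided because 2 would self-condense.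

Step 2
Reactants: 5 1-(benzyloxy)-4-bromobenzene; 4 bis(4-methoxybenzyl) squarate
Product: 8 3-[4-(benzyloxy)phenyl]-4-[(4-methoxybenzyl)oxy]cyclobut-3-ene-1,2-dione, via aryllithium 6 (not isolated), via lithium alkoxide 7 (not isolated)
Conditions: n-BuLi, THF, −78 °C; add to 4, THF, −78 °C; then (CF3CO)2O, −78 → 0 °C; aq. NaHCO3
Reagents that add atoms: none
Why: Bromine–lithium exchange gives the aryllithium, which adds once in 1,2 fashion to a squarate carbonyl at low temperature. Trifluoroacetylation of the alkoxide triggers allylic ionisation, and the resulting oxocarbenium ion loses its 4-methoxybenzyl group from oxygen as the trifluoroacetate, unveiling the second ketone (squarate addition and rearrangement to a 3-alkoxy-4-arylcyclobutenedione).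

Step 3
Reactants: 9 4-(benzyloxy)benzaldehyde; 10 (benzyloxymethyl)triphenylphosphonium chloride
Product: 12 1-(benzyloxy)-4-[2-(benzyloxy)ethenyl]benzene (E/Z mixture), via phosphorus ylide 11 (not isolated)
Conditions: KOt-Bu, THF, 0 °C; then 9, 0 °C → rt
Reagents that add atoms: none
Why: Wittig alkoxymethylenation of an aromatic aldehyde with a reactive α-alkoxy ylide. The geometry of the enol ether is unimportant because both isomers pass through the same oxocarbenium ion in step 4.

Step 4
Reactants: 12 1-(benzyloxy)-4-[2-(benzyloxy)ethenyl]benzene (E/Z mixture)
Product: 14 1-(benzyloxy)-4-[(Z)-2-(benzyloxy)-1-bromoethenyl]benzene, via dibromide 13 (not isolated)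
Conditions: Br2, CH2Cl2, −78 °C; then DBU, −78 °C → rt; chromatography on Et3N-deactivated silica
Reagents that add atoms: bromine, BrBr
Why: Bromination and dehydrobromination of an enol ether: the α-bromo ether of 13 ionises to an oxocarbenium ion, which loses the acidified benzylic proton and leaves bromine on the aryl-bearing carbon. The Z isomer (bromine cis to the benzyloxy group, aryl trans) should predominate because it keeps the large aryl group away from the ether oxygen.

Step 5
Reactants: 14 1-(benzyloxy)-4-[(Z)-2-(benzyloxy)-1-bromoethenyl]benzene; 8 3-[4-(benzyloxy)phenyl]-4-[(4-methoxybenzyl)oxy]cyclobut-3-ene-1,2-dione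
Product: 17 racemic 3-[4-(benzyloxy)phenyl]-1-{(Z)-2-(benzyloxy)-1-[4-(benzyloxy)phenyl]ethenyl}-2-[(4-methoxybenzyl)oxy]-4-oxocyclobut-2-en-1-yl benzoate, via alkenyllithium 15 (not isolated), via lithium alkoxide 16 (not isolated)
Conditions: t-BuLi (2 equiv), THF, −78 °C; add to 8, THF, −78 °C; then BzCl, −78 → −20 °C; aq. NaHCO3; Et3N-deactivated silica
Reagents that add atoms: benzoyl chloride, O=C(Cl)c1ccccc1
Why: Bromine–lithium exchange proceeds with retention and gives the alkenyllithium with lithium cis to the ether oxygen, where it is chelated and cannot undergo anti β-elimination. It adds in 1,2 fashion to the more electrophilic carbonyl of 8 (the one next to the alkoxy-bearing carbon, the other being a vinylogous ester), and the tertiary lithium alkoxide is acylated in situ. The new quaternary carbon forms as a racemate and is destroyed in step 6.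

Step 6
Reactants: 17 racemic 3-[4-(benzyloxy)phenyl]-1-{(Z)-2-(benzyloxy)-1-[4-(benzyloxy)phenyl]ethenyl}-2-[(4-methoxybenzyl)oxy]-4-oxocyclobut-2-en-1-yl benzoate
Product: 20 5-(benzyloxy)-3,6-bis[4-(benzyloxy)phenyl]-4-hydroxy-2-[(4-methoxybenzyl)oxy]phenyl benzoate, via dienylketene 18 (not isolated), via cyclohexadienone 19 (not isolated)
Conditions: PhMe (0.02 M, degassed), 110 °C, base-washed glassware
Reagents that add atoms: none
Why: Heating should induce conrotatory 4π electrocyclic opening of the cyclobutenone, breaking the bond between the sp3 carbon (C1 of the target ring) and the carbonyl carbon (C4) to give dienylketene 18. A disrotatory 6π electrocyclisation then joins the ketene carbon C4 to the benzyloxy-bearing alkene carbon C5, which is the mode by which the only new ring, the central six-membered ring, is closed; cyclohexadienone 19 then enolises to the phenol with gain of aromaticity. The closest known reaction type is the Moore-type thermal ring expansion of squarate-derived 4-alkenyl-4-oxygenated cyclobutenones to hydroquinone derivatives. No stereocentre survives: the quaternary carbon of 17 becomes trigonal on ring opening and the sp3 carbon C5 of 19 is erased by tautomerisation, so the racemic nature of 17 and the geometry of its alkene have no consequence for 20. The selectivity required is torquoselectivity: the benzoyloxy group must rotate outward so that the alkenyl group ends up cis to the ketene-bearing carbon, and the outward preference of an oxygen lone-pair donor should outweigh the steric preference of the alkenyl group, although an acyloxy group is a weaker donor than hydroxyl or silyloxy. The cis benzyloxy group on C5 points into the closing ring, but the ketene terminus is sp-hybridised and unhindered, so closure should stay faster than any intermolecular reaction of the ketene under dilute, aprotic conditions. Acid-free glassware protects the ionisable β-alkoxyallylic benzoate of 17 until it has opened. The positions of the four oxygens in 20 (free hydroxyl at C4, benzyl ether at C5, benzoate at C1, 4-methoxybenzyl ether at C2) follow from the connectivity of 17 alone.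

Step 7
Reactants: 20 5-(benzyloxy)-3,6-bis[4-(benzyloxy)phenyl]-4-hydroxy-2-[(4-methoxybenzyl)oxy]phenyl benzoate
Product: 21 4,5-bis(benzyloxy)-3,6-bis[4-(benzyloxy)phenyl]-2-[(4-methoxybenzyl)oxy]phenyl benzoate
Conditions: BnBr, K2CO3, DMF, 0 °C → rt
Reagents that add atoms: benzyl bromide, BrCc1ccccc1
Why: Williamson etherification of the single free phenol (O4), which must be masked before O2 is unveiled. The benzoate is para to the phenoxide and flanked by two ortho substituents, so acyl transfer should not compete with fast O-benzylation.

Step 8
Reactants: 21 4,5-bis(benzyloxy)-3,6-bis[4-(benzyloxy)phenyl]-2-[(4-methoxybenzyl)oxy]phenyl benzoate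
Product: 23 4,5-bis(benzyloxy)-3,6-bis[4-(benzyloxy)phenyl]-1,2-phenylene dibenzoate, via phenol 22 (not isolated)
Conditions: CF3CO2H (10% v/v), 1,3-dimethoxybenzene, CH2Cl2, 0 °C; evaporate (PhMe); then BzCl, pyridine, cat. DMAP, CH2Cl2, 0 °C → rt
Reagents that add atoms: benzoyl chloride, O=C(Cl)c1ccccc1
Why: Acidolysis should cleave the 4-methoxybenzyl aryl ether much faster than the benzyl ethers because of the stabilised cation, which the electron-rich scavenger intercepts by Friedel–Crafts alkylation. Nucleophile-catalysed acylation then benzoylates the only free hydroxyl; benzoyl migration between O1 and O2 in 22 would not change the outcome.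

Step 9
Reactants: 23 4,5-bis(benzyloxy)-3,6-bis[4-(benzyloxy)phenyl]-1,2-phenylene dibenzoate
Product: 24 4,5-dihydroxy-3,6-bis(4-hydroxyphenyl)-1,2-phenylene dibenzoate (target CNP0216579.0)
Conditions: H2 (1 atm), 10% Pd/C, EtOAc–THF, rt; filtration and work-up under Ar
Reagents that add atoms: none
Why: Catalytic hydrogenolysis cleaves the four benzyl aryl ethers while aryl benzoates are inert under neutral hydrogenation. Each benzoate has an aryl-bearing carbon, not a hydroxyl, as its outer neighbour, so no acyl migration to the new catechol is possible, and the aprotic solvent excludes transesterification.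

## Compound list

1 | squaric acid (3,4-dihydroxycyclobut-3-ene-1,2-dione) | O=C1C(O)=C(O)C1=O | starting material
2 | 4-methoxybenzyl alcohol | COc1ccc(CO)cc1 | starting material
3 | squaryl dichloride (3,4-dichlorocyclobut-3-ene-1,2-dione) | O=C1C(Cl)=C(Cl)C1=O | intermediate (not isolated)
4 | bis(4-methoxybenzyl) squarate (3,4-bis[(4-methoxybenzyl)oxy]cyclobut-3-ene-1,2-dione) | O=C1C(OCc2ccc(OC)cc2)=C(OCc2ccc(OC)cc2)C1=O | intermediate
5 | 1-(benzyloxy)-4-bromobenzene | Brc1ccc(OCc2ccccc2)cc1 | starting material
6 | [4-(benzyloxy)phenyl]lithium | [Li]c1ccc(OCc2ccccc2)cc1 | intermediate (not isolated)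
7 | lithium 1-[4-(benzyloxy)phenyl]-2,3-bis[(4-methoxybenzyl)oxy]-4-oxocyclobut-2-en-1-olate (racemic) | [Li]OC1(c2ccc(OCc3ccccc3)cc2)C(OCc2ccc(OC)cc2)=C(OCc2ccc(OC)cc2)C1=O | intermediate (not isolated)
8 | 3-[4-(benzyloxy)phenyl]-4-[(4-methoxybenzyl)oxy]cyclobut-3-ene-1,2-dione | O=C1C(=O)C(c2ccc(OCc3ccccc3)cc2)=C1OCc1ccc(OC)cc1 | intermediate
9 | 4-(benzyloxy)benzaldehyde | O=Cc1ccc(OCc2ccccc2)cc1 | starting material
10 | (benzyloxymethyl)triphenylphosphonium chloride | [Cl-].c1ccc(COC[P+](c2ccccc2)(c2ccccc2)c2ccccc2)cc1 | starting material
11 | (benzyloxymethylidene)triphenylphosphorane | C(OCc1ccccc1)=P(c1ccccc1)(c1ccccc1)c1ccccc1 | intermediate (not isolated)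
12 | 1-(benzyloxy)-4-[2-(benzyloxy)ethenyl]benzene (E/Z mixture) | C(=Cc1ccc(OCc2ccccc2)cc1)OCc1ccccc1 | intermediate
13 | 1-(benzyloxy)-4-[2-(benzyloxy)-1,2-dibromoethyl]benzene (mixture of diastereomers) | BrC(OCc1ccccc1)C(Br)c1ccc(OCc2ccccc2)cc1 | intermediate (not isolated)
14 | 1-(benzyloxy)-4-[(Z)-2-(benzyloxy)-1-bromoethenyl]benzene | Br/C(c1ccc(OCc2ccccc2)cc1)=C\OCc1ccccc1 | intermediate
15 | {(E)-2-(benzyloxy)-1-[4-(benzyloxy)phenyl]ethenyl}lithium (lithium cis to the benzyloxy oxygen) | [Li]/C(c1ccc(OCc2ccccc2)cc1)=C\OCc1ccccc1 | intermediate (not isolated)
16 | lithium 3-[4-(benzyloxy)phenyl]-1-{(Z)-2-(benzyloxy)-1-[4-(benzyloxy)phenyl]ethenyl}-2-[(4-methoxybenzyl)oxy]-4-oxocyclobut-2-en-1-olate (racemic) | [Li]OC1(/C(c2ccc(OCc3ccccc3)cc2)=C\OCc2ccccc2)C(OCc2ccc(OC)cc2)=C(c2ccc(OCc3ccccc3)cc2)C1=O | intermediate (not isolated)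
17 | 3-[4-(benzyloxy)phenyl]-1-{(Z)-2-(benzyloxy)-1-[4-(benzyloxy)phenyl]ethenyl}-2-[(4-methoxybenzyl)oxy]-4-oxocyclobut-2-en-1-yl benzoate (racemic) | O=C1C(c2ccc(OCc3ccccc3)cc2)=C(OCc2ccc(OC)cc2)C1(OC(=O)c1ccccc1)/C(c1ccc(OCc2ccccc2)cc1)=C\OCc1ccccc1 | intermediate (key-step precursor)
18 | (3Z,5Z)-6-(benzyloxy)-2,5-bis[4-(benzyloxy)phenyl]-3-[(4-methoxybenzyl)oxy]-1-oxohexa-1,3,5-trien-4-yl benzoate | O=C=C(c1ccc(OCc2ccccc2)cc1)/C(OCc1ccc(OC)cc1)=C(OC(=O)c1ccccc1)\C(c1ccc(OCc2ccccc2)cc1)=C/OCc1ccccc1 | intermediate (not isolated)
19 | 3-(benzyloxy)-2,5-bis[4-(benzyloxy)phenyl]-6-[(4-methoxybenzyl)oxy]-4-oxocyclohexa-1,5-dien-1-yl benzoate (racemic) | O=C1C(c2ccc(OCc3ccccc3)cc2)=C(OCc2ccc(OC)cc2)C(OC(=O)c2ccccc2)=C(c2ccc(OCc3ccccc3)cc2)C1OCc1ccccc1 | intermediate (not isolated)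
20 | 5-(benzyloxy)-3,6-bis[4-(benzyloxy)phenyl]-4-hydroxy-2-[(4-methoxybenzyl)oxy]phenyl benzoate | Oc1c(-c2ccc(OCc3ccccc3)cc2)c(OCc2ccc(OC)cc2)c(OC(=O)c2ccccc2)c(-c2ccc(OCc3ccccc3)cc2)c1OCc1ccccc1 | intermediate (key-step product)
21 | 4,5-bis(benzyloxy)-3,6-bis[4-(benzyloxy)phenyl]-2-[(4-methoxybenzyl)oxy]phenyl benzoate | O=C(Oc1c(OCc2ccc(OC)cc2)c(-c2ccc(OCc3ccccc3)cc2)c(OCc2ccccc2)c(OCc2ccccc2)c1-c1ccc(OCc2ccccc2)cc1)c1ccccc1 | intermediate
22 | 4,5-bis(benzyloxy)-3,6-bis[4-(benzyloxy)phenyl]-2-hydroxyphenyl benzoate | O=C(Oc1c(O)c(-c2ccc(OCc3ccccc3)cc2)c(OCc2ccccc2)c(OCc2ccccc2)c1-c1ccc(OCc2ccccc2)cc1)c1ccccc1 | intermediate (not isolated)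
23 | 4,5-bis(benzyloxy)-3,6-bis[4-(benzyloxy)phenyl]-1,2-phenylene dibenzoate | O=C(Oc1c(OC(=O)c2ccccc2)c(-c2ccc(OCc3ccccc3)cc2)c(OCc2ccccc2)c(OCc2ccccc2)c1-c1ccc(OCc2ccccc2)cc1)c1ccccc1 | intermediate
24 | 4,5-dihydroxy-3,6-bis(4-hydroxyphenyl)-1,2-phenylene dibenzoate | O=C(Oc1c(OC(=O)c2ccccc2)c(-c2ccc(O)cc2)c(O)c(O)c1-c1ccc(O)cc1)c1ccccc1 | target

## Step count and risk assessment

Total step count: 9. Longest linear sequence: 7 steps (steps 1, 2, 5, 6, 7, 8, 9; the branch through steps 3 and 4 is equally long).

Least certain steps:

Step 6 (key step). The most likely failure is erosion of torquoselectivity, because an acyloxy group is a weaker donor than an alkoxy or silyloxy group. Inward rotation of the benzoate would leave the alkenyl group remote from the ketene and divert it to lactone-type products. A second risk is ionisation or allylic transposition of the β-alkoxyallylic benzoate before ring opening. The fallback sets out from 16 and returns at 23. Alkoxide 16 is trapped with Et3SiCl instead of BzCl to give the triethylsilyl ether F1, the classical strongly donating substituent for this ring expansion. Heating F1 in toluene should give the silyloxyphenol F2. The free O4 hydroxyl of F2 is benzylated under Mitsunobu conditions (benzyl alcohol, PPh3, DIAD), which spare the aryl silyl ether, to give the tetrabenzyl silyl ether F3. Acidolysis (CF3CO2H, 1,3-dimethoxybenzene) followed by Bu4NF buffered with AcOH removes both the 4-methoxybenzyl and the silyl group to give the catechol F4. Because the target is mirror-symmetric, double benzoylation of F4 (BzCl, pyridine, DMAP) gives 23 directly, so the detour costs no extra step.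

Step 5. Possible failures are loss of the alkenyllithium (isomerisation to the form with lithium anti to the benzyloxy group followed by β-elimination, or proton abstraction), conjugate addition–elimination at the alkoxy-bearing carbon of 8, and incomplete acylation or anion-accelerated ring opening of the hindered tertiary alkoxide on warming. The fallback sets out from 16 and returns at 17: the alkoxide is protonated at −78 °C with aqueous NH4Cl and the tertiary carbinol F5 is isolated on deactivated silica. It is then acylated in a separate operation with benzoic anhydride, Et3N and DMAP, which separates the carbon–carbon bond formation from the esterification and allows each to be optimised.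

Step 4. Possible failures are ionisation at the benzylic bromide (giving elimination in the wrong direction), electrophilic bromination of the electron-rich rings, and formation of a geometric mixture that lowers the supply of the Z bromide. The fallback sets out from 12 and returns at 14: treatment of 12 with N-bromosuccinimide in the presence of benzyl alcohol gives the bromo acetal F6 by bromoacetalisation. This is an isolable compound with no α-bromo ether, in which only the acetal carbon can ionise. Me3SiOTf and i-Pr2NEt then remove one benzyloxy group to regenerate the enol ether with bromine fixed on the aryl-bearing carbon, giving 14.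

Step 1. Possible failures are conversion of the benzylic alcohol to its chloride by HCl or chloride, addition of the amine to the dichloride, and incomplete double substitution. The fallback sets out from 1 and returns at 4: squaric acid is precipitated from water with AgNO3 as disilver squarate F7, which is dried and O-alkylated with 4-methoxybenzyl chloride in Et2O. The ester is thus made by forming the O–CH2 bond instead of the ring C–O bond, with no acid chloride and no acid.

Step 7. Possible failures are intermolecular benzoyl transfer from O1 to the phenoxide, ester cleavage by adventitious hydroxide under the basic conditions, and slow alkylation of the doubly flanked phenol. The fallback sets out from 20 and returns at 21: Mitsunobu etherification with benzyl alcohol, PPh3 and DIAD in THF activates the alcohol instead of generating a free phenoxide, and gives 21 directly without a new intermediate.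

## Further compounds

F1 | step 6 | 2-[4-(benzyloxy)phenyl]-4-{(Z)-2-(benzyloxy)-1-[4-(benzyloxy)phenyl]ethenyl}-3-[(4-methoxybenzyl)oxy]-4-[(triethylsilyl)oxy]cyclobut-2-en-1-one (racemic) | O=C1C(c2ccc(OCc3ccccc3)cc2)=C(OCc2ccc(OC)cc2)C1(O[Si](CC)(CC)CC)/C(c1ccc(OCc2ccccc2)cc1)=C\OCc1ccccc1
F2 | step 6 | 2-(benzyloxy)-3,6-bis[4-(benzyloxy)phenyl]-5-[(4-methoxybenzyl)oxy]-4-[(triethylsilyl)oxy]phenol | Oc1c(-c2ccc(OCc3ccccc3)cc2)c(OCc2ccc(OC)cc2)c(O[Si](CC)(CC)CC)c(-c2ccc(OCc3ccccc3)cc2)c1OCc1ccccc1
F3 | step 6 | {4,5-bis(benzyloxy)-3,6-bis[4-(benzyloxy)phenyl]-2-[(4-methoxybenzyl)oxy]phenoxy}triethylsilane | CC[Si](CC)(CC)Oc1c(OCc2ccc(OC)cc2)c(-c2ccc(OCc3ccccc3)cc2)c(OCc2ccccc2)c(OCc2ccccc2)c1-c1ccc(OCc2ccccc2)cc1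
F4 | step 6 | 4,5-bis(benzyloxy)-3,6-bis[4-(benzyloxy)phenyl]benzene-1,2-diol | Oc1c(O)c(-c2ccc(OCc3ccccc3)cc2)c(OCc2ccccc2)c(OCc2ccccc2)c1-c1ccc(OCc2ccccc2)cc1
F5 | step 5 | 2-[4-(benzyloxy)phenyl]-4-{(Z)-2-(benzyloxy)-1-[4-(benzyloxy)phenyl]ethenyl}-4-hydroxy-3-[(4-methoxybenzyl)oxy]cyclobut-2-en-1-one (racemic) | O=C1C(c2ccc(OCc3ccccc3)cc2)=C(OCc2ccc(OC)cc2)C1(O)/C(c1ccc(OCc2ccccc2)cc1)=C\OCc1ccccc1
F6 | step 4 | 1-(benzyloxy)-4-[2,2-bis(benzyloxy)-1-bromoethyl]benzene (racemic) | BrC(c1ccc(OCc2ccccc2)cc1)C(OCc1ccccc1)OCc1ccccc1
F7 | step 1 | disilver squarate | [Ag+].[Ag+].[O-]C1=C([O-])C(=O)C1=O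
F0 | step 7 | none | none
A1 | alternative 1 | 2,2-di-tert-butyl-4,7-bis[4-(benzyloxy)phenyl]-5,6-bis(4,4,5,5-tetramethyl-1,3,2-dioxaborolan-2-yl)-1,3,2-benzodioxasilole | CC(C)(C)[Si]1(C(C)(C)C)Oc2c(O1)c(-c1ccc(OCc3ccccc3)cc1)c(B1OC(C)(C)C(C)(C)O1)c(B1OC(C)(C)C(C)(C)O1)c2-c1ccc(OCc2ccccc2)cc1
A2 | alternative 1 | di-tert-butylbis({[4-(benzyloxy)phenyl]ethynyl}oxy)silane | CC(C)(C)[Si](OC#Cc1ccc(OCc2ccccc2)cc1)(OC#Cc1ccc(OCc2ccccc2)cc1)C(C)(C)C
A3 | alternative 1 | 1,2-bis(4,4,5,5-tetramethyl-1,3,2-dioxaborolan-2-yl)ethyne | CC1(C)OB(OC1(C)C)C#CB1OC(C)(C)C(C)(C)O1
A4 | alternative 2 | methyl 3-[4-(benzyloxy)phenyl]-2-oxopropanoate | COC(=O)C(=O)Cc1ccc(OCc2ccccc2)cc1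
A5 | alternative 2 | 2,5-dihydroxy-3,6-bis[4-(benzyloxy)phenyl]-1,4-benzoquinone | O=C1C(O)=C(c2ccc(OCc3ccccc3)cc2)C(=O)C(O)=C1c1ccc(OCc2ccccc2)cc1
A6 | alternative 3 | 3,6-bis[4-(benzyloxy)phenyl]benzene-1,2-diol | Oc1c(O)c(-c2ccc(OCc3ccccc3)cc2)ccc1-c1ccc(OCc2ccccc2)cc1
A7 | alternative 3 | 4,5-bis(benzyloxy)-3,6-bis[4-(benzyloxy)phenyl]cyclohexa-3,5-diene-1,2-dione | O=C1C(=O)C(c2ccc(OCc3ccccc3)cc2)=C(OCc2ccccc2)C(OCc2ccccc2)=C1c1ccc(OCc2ccccc2)cc1
A8 | alternative 3 | benzyl alcohol | OCc1ccccc1
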